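**The vessel.** Charge a closed, stirred, isothermal flask with starting material, protic impurity, free catalyst and added ligand, then ask what the catalyst charge does to the rate at an early look.

| flask | starting material | protic impurity | free catalyst | added ligand | remark |
|---|---|---|---|---|---|
| Thursday's | 0.25 M | 0.050 M | 2.5 mol% | 4.5 mM | run made earlier |
| Sunday's | 0.25 M | 0.050 M | 2.5 mol% | 18 mM | run made earlier |
| Saturday's | 0.38 M | 0.050 M | 2.5 mol% | 9.1 mM | run made earlier |
| flask | 0.25 M | 0.0500 M | 2.5 mol% | 9.1 mM |  |

| run | time / h | product / % | starting material / % |
|---|---|---|---|
| Thursday's | 2.00 | 3 | 75 |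
| Thursday's | 6.00 | 11 | 67 |
| Thursday's | 12.0 | 26 | 55 |
| Thursday's | 15.0 | 27 | 53 |
| Thursday's | 25.0 | 40 | 40 |
| Sunday's | 5.00 | 6 | 72 |
| Sunday's | 10.0 | 10 | 68 |
| Sunday's | 15.0 | 16 | 63 |
| Sunday's | 20.0 | 22 | 58 |
| Sunday's | 25.0 | 26 | 53 |
| Saturday's | 5.00 | 12 | 73 |
| Saturday's | 10.0 | 19 | 65 |
| Saturday's | 15.0 | 28 | 58 |
| Saturday's | 20.0 | 37 | 51 |
| Saturday's | 25.0 | 44 | 40 |

(readings scatter by 1.5 percentage points)

- what is bound to the catalyst counts as converted

1. factor on the rate of making product when 5.0% of the starting material are converted if free catalyst is charged twice over
2. factor on the rate when 5.0% of the starting material are converted if free catalyst is charged at 0.5 mol% instead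

**First way.** Read the hours. In Thursday's run 22.0% of the starting material is missing from both columns at 2.00 h, and impurity charge plus catalyst loading comes to 22.5% of it. In Saturday's run the gap at 5.00 h is 15.0%, against 15.7% from the charge. Readings and charges are different things, so trust this early loss. Product then climbs steadily, and if catalyst simply multiplies that slope, doubling it gives a factor of 2.

**Second way.** Now place the look. Its 5.0% is less than the 20.0% that the impurity takes, so it falls inside the early loss. There, conversion is the clock. Loss to the impurity (call it quench) and capture by catalyst both consume starting material, so divide one rate by the other and time drops out. Take catalyst charge over impurity charge, 0.125, and call it the race ratio. Assuming equal rate constants, this is capture over quench, and the time to the look scales as one over one plus that ratio. Take the rate there as charge times elapsed time. My reckoning gives 1.80 on doubling and 0.220 at 0.5 mol%.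

**The parting.** The two ways differ on doubling. Suspect the first, because it reads a slope from hours after a look that lies inside the early loss.

**The forecast.** It gives 2 and 0.2, adding “The burst period at 5% conversion adds uncertainty”. My numbers are lower on doubling and higher at the small charge.

**The flask.** It gives 1.72 and 0.227.

    starting material + free catalyst ⇌ catalyst intermediate A (K = 9.50 L mol⁻¹, k = 22.0 L mol⁻¹ h⁻¹)
    catalyst intermediate A ⇌ catalyst intermediate B (K = 64.0, k = 9.60 h⁻¹)
    catalyst intermediate B → free catalyst + product (k = 1.50 h⁻¹)
    free catalyst + added ligand ⇌ idle complex (K = 250 L mol⁻¹, k = 160 L mol⁻¹ h⁻¹)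
    starting material + protic impurity → quenched substrate (k = 33.0 L mol⁻¹ h⁻¹)

In the flask the look comes at 1.96 min, inside an induction period: 80.7% of the catalyst is free then, more than the 19.2% after 4.00 h, and capture starts at 0.0833 of the quench rate, the race ratio times the two rate constants' quotient. With catalyst intermediates A and B in line, square the clock factor: doubling then gives 1.72, and a charge of 0.5 mol% gives 0.227.

(All runs are simulated with constants of no real substance, and the scatter is random.)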